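**Plan**

1. The lactone C3–CH2(ring C) bond is cut first (enolate alkylation). This gives lactone 20, which carries the whole ring A/ring B side chain, and the dihydrobenzofuran-5-ylmethyl bromide 33.
2. In 20 the C7–C8 bond comes from an anti-aldol of a ring B arylacetyl imide with O-benzylvanillin; the aryl–CH2CO bond comes from the aryl bromide of lactone 9.
3. Lactone 9 is cut at O1–C2. Atoms O1–C5–C4, with the ring B benzylic CH2 on C4, are (without O1) the mirror-symmetric 3-(arylmethyl)cyclobutanone 8. Its benzylic CH2, C4 and C5 are the allyl chain of eugenol; C2 and C3 come from dichloroketene.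
4. Bromide 33: O1′–C2′ by acid-induced closure, C2′–C3′ by a syn-aldol of a ring C arylacetyl imide (from methyl 5-bromovanillate) with the same aldehyde.
5. Forward order: cyclobutanone, then the lactone ring (step 5), then the ring B side chain; the dihydrobenzofuran ring is made separately; union at C3; deprotection.
6. Stereochemistry: C4 from the catalyst in the ring expansion; C3 trans to C4 by substrate control; C7/C8 and C3′ from (S)-4-benzyloxazolidinone (magnesium-chelate anti-aldol and boron syn-aldol); C2′ from trans-selective ring closure.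

Key step: step 5

Labels: lactone O1, C2 (C=O), C3, C4, C5. Ring A is the guaiacyl ring on carbinol C7. Ring B is the phenol ring joined to C4 through CH2 and carrying C8 (C9 is the CH2OH on C8). Ring C is the benzo ring of the dihydrobenzofuran (O1′, C2′, C3′). Ring D is the aryl group on C2′.

Remark: methyl 3-bromo-4-hydroxy-5-methoxybenzoate, 4-(benzyloxy)-3-methoxybenzaldehyde and the Reformatsky reagent solution 10 are taken as purchasable (each is otherwise one step from methyl vanillate, vanillin or tert-butyl bromoacetate).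

Remark: the antipode of the N,N′-dioxide ligand in step 5 is the one whose sense of induction gives the (R)-lactone; this is to be confirmed on the first batch by correlation with known (R)-4-benzyl-type butyrolactones.

**Route**

Step 1
Reactants: 1 eugenol
Product: 2 4-allyl-2-bromo-6-methoxyphenol
Conditions: NBS, i-Pr2NH (cat.), CH2Cl2, 0 °C
Reagents that add atoms: N-bromosuccinimide, O=C1CCC(=O)N1Br
Why: Amine-mediated NBS bromination of a phenol (electrophilic aromatic substitution) is ortho-selective, and since the para position carries the allyl group and the other ortho position the methoxy group, bromine should enter C6 without touching the alkene.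

Step 2
Reactants: 2 4-allyl-2-bromo-6-methoxyphenol, 3 benzyl bromide
Product: 4 5-allyl-2-(benzyloxy)-1-bromo-3-methoxybenzene
Conditions: BnBr, K2CO3, DMF, rt
Reagents that add atoms: benzyl bromide (3), BrCc1ccccc1
Why: Williamson ether synthesis on the phenoxide; the benzyl ether should survive the ketene, peracid, organozinc, enolate and hydride steps and is removed only in the final hydrogenolysis.

Step 3
Reactants: 4 5-allyl-2-(benzyloxy)-1-bromo-3-methoxybenzene, 5 trichloroacetyl chloride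
Product: 7 rac-3-{[4-(benzyloxy)-3-bromo-5-methoxyphenyl]methyl}-2,2-dichlorocyclobutan-1-one, via dichloroketene 6 (not isolated)
Conditions: Cl3CCOCl, Zn(Cu), Et2O/DME, rt to 35 °C
Reagents that add atoms: trichloroacetyl chloride (5), ClC(=O)C(Cl)(Cl)Cl
Why: Dichloroketene, formed in the flask by zinc dechlorination of the acid chloride, undergoes the thermal ketene–alkene (2+2) cycloaddition with the terminal alkene, the carbonyl carbon bonding to the terminal CH2; the stereocenter formed here is erased in step 4.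

Step 4
Reactants: 7 rac-3-{[4-(benzyloxy)-3-bromo-5-methoxyphenyl]methyl}-2,2-dichlorocyclobutan-1-one
Product: 8 3-{[4-(benzyloxy)-3-bromo-5-methoxyphenyl]methyl}cyclobutan-1-one
Conditions: Zn, AcOH, rt to 50 °C
Reagents that add atoms: none
Why: Reductive dehalogenation of the α,α-dichloroketone by zinc in acetic acid removes both chlorines, leaves the aryl bromide and benzyl ether alone, and gives the mirror-symmetric cyclobutanone.

Step 5
Reactants: 8 3-{[4-(benzyloxy)-3-bromo-5-methoxyphenyl]methyl}cyclobutan-1-one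
Product: 9 (4R)-4-{[4-(benzyloxy)-3-bromo-5-methoxyphenyl]methyl}oxolan-2-one
Conditions: Sc(OTf)3 (cat.), C2-symmetric amino acid-derived N,N′-dioxide bis(2,6-diisopropylanilide) ligand (cat.), m-CPBA, EtOAc, −20 °C
Reagents that add atoms: 3-chloroperoxybenzoic acid, OOC(=O)c1cccc(Cl)c1
Why: The peracid adds to the scandium-bound carbonyl of 8 to give a Criegee adduct, and one of the two enantiotopic ring CH2 groups then shifts from carbon to oxygen antiperiplanar to the breaking O–O bond, which places O1 between C2 and C5. The closest known reaction is the catalytic asymmetric Baeyer–Villiger desymmetrization of 3-substituted cyclobutanones with a trivalent scandium–N,N′-dioxide complex and m-CPBA. The five-membered lactone arises by ring expansion of the four-membered ketone (a 1,2-shift of a ring carbon onto oxygen with retention at the migrating carbon), not by an exo or endo cyclization. The new stereocenter C4 is set by the chiral ligand sphere on scandium, which decides which CH2 can reach the migrating geometry. The step needs only enantiotopic-group selection, because the mirror plane through C1 and C3 of 8 makes both directions of insertion the same constitution. Release of four-ring strain should let the reaction run at −20 °C, where the electron-rich arene, the benzyl ether and the aryl bromide are not oxidized.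

Step 6
Reactants: 9 (4R)-4-{[4-(benzyloxy)-3-bromo-5-methoxyphenyl]methyl}oxolan-2-one, 10 (2-tert-butoxy-2-oxoethyl)zinc bromide
Product: 11 tert-butyl 2-[2-(benzyloxy)-3-methoxy-5-{[(3R)-5-oxooxolan-3-yl]methyl}phenyl]acetate
Conditions: Pd2(dba)3 (cat.), XPhos, THF, 60 °C
Reagents that add atoms: (2-tert-butoxy-2-oxoethyl)zinc bromide (10), CC(C)(C)OC(=O)C[Zn]Br
Why: Negishi-type coupling of a Reformatsky reagent with an aryl bromide under zerovalent palladium catalysis with a bulky biarylphosphine is mild enough to leave the lactone and its α-CH2 untouched, and puts the CH2CO2t-Bu unit on ring B.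

Step 7
Reactants: 11 tert-butyl 2-[2-(benzyloxy)-3-methoxy-5-{[(3R)-5-oxooxolan-3-yl]methyl}phenyl]acetate
Product: 12 2-[2-(benzyloxy)-3-methoxy-5-{[(3R)-5-oxooxolan-3-yl]methyl}phenyl]acetic acid
Conditions: CF3CO2H, CH2Cl2, 0 °C to rt
Reagents that add atoms: none
Why: Acidolysis of the tert-butyl ester with loss of isobutene frees the arylacetic acid, while the lactone and the aryl benzyl and methyl ethers are stable to cold trifluoroacetic acid.

Step 8
Reactants: 12 2-[2-(benzyloxy)-3-methoxy-5-{[(3R)-5-oxooxolan-3-yl]methyl}phenyl]acetic acid, 13 (4S)-4-benzyl-1,3-oxazolidin-2-one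
Product: 15 (4S)-4-benzyl-3-{2-[2-(benzyloxy)-3-methoxy-5-{[(3R)-5-oxooxolan-3-yl]methyl}phenyl]acetyl}-1,3-oxazolidin-2-one, via mixed pivalic anhydride 14 (not isolated)
Conditions: t-BuCOCl, Et3N, THF, −20 °C; then 13, LiCl, rt
Reagents that add atoms: (4S)-4-benzyl-1,3-oxazolidin-2-one (13), O=C1N[C@@H](Cc2ccccc2)CO1
Why: Mixed-anhydride N-acylation of the oxazolidinone assisted by LiCl needs no strong base and so spares the lactone; the nucleophile attacks the less hindered arylacetyl carbonyl of the anhydride.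

Step 9
Reactants: 15 (4S)-4-benzyl-3-{2-[2-(benzyloxy)-3-methoxy-5-{[(3R)-5-oxooxolan-3-yl]methyl}phenyl]acetyl}-1,3-oxazolidin-2-one, 16 4-(benzyloxy)-3-methoxybenzaldehyde
Product: 18 (4S)-4-benzyl-3-[(2R,3S)-2-[2-(benzyloxy)-3-methoxy-5-{[(3R)-5-oxooxolan-3-yl]methyl}phenyl]-3-[4-(benzyloxy)-3-methoxyphenyl]-3-hydroxypropanoyl]-1,3-oxazolidin-2-one, via trimethylsilyl ether 17 (not isolated)
Conditions: MgCl2 (cat.), Et3N, Me3SiCl, EtOAc, rt; then 1 M HCl, THF, rt
Reagents that add atoms: 4-(benzyloxy)-3-methoxybenzaldehyde (16), COc1cc(C=O)ccc1OCc1ccccc1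
Why: In the magnesium halide-catalyzed direct anti-aldol of an N-acyloxazolidinone with a non-enolizable aromatic aldehyde, the chelated Z-enolate adds through a boat-like transition state on the face opposite the 4-benzyl group and the aldolate is trapped by Me3SiCl, which should set C8 and C7 in the anti (2R,3S) arrangement.

Step 10
Reactants: 18 (4S)-4-benzyl-3-[(2R,3S)-2-[2-(benzyloxy)-3-methoxy-5-{[(3R)-5-oxooxolan-3-yl]methyl}phenyl]-3-[4-(benzyloxy)-3-methoxyphenyl]-3-hydroxypropanoyl]-1,3-oxazolidin-2-one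
Product: 19 (4R)-4-({4-(benzyloxy)-3-[(1S,2S)-1-[4-(benzyloxy)-3-methoxyphenyl]-1,3-dihydroxypropan-2-yl]-5-methoxyphenyl}methyl)oxolan-2-one
Conditions: NaBH4, THF/H2O, 0 °C to rt
Reagents that add atoms: none
Why: Reductive removal of the auxiliary: NaBH4 in wet THF reduces the activated imide carbonyl to the primary alcohol C9 faster than it attacks the γ-lactone, and C7 and C8 are not touched.

Step 11
Reactants: 19 (4R)-4-({4-(benzyloxy)-3-[(1S,2S)-1-[4-(benzyloxy)-3-methoxyphenyl]-1,3-dihydroxypropan-2-yl]-5-methoxyphenyl}methyl)oxolan-2-one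
Product: 20 (4R)-4-({4-(benzyloxy)-3-[(1S,2S)-1-[4-(benzyloxy)-3-methoxyphenyl]-1,3-bis{[tert-butyl(dimethyl)silyl]oxy}propan-2-yl]-5-methoxyphenyl}methyl)oxolan-2-one
Conditions: t-BuMe2SiOTf, 2,6-lutidine, CH2Cl2, −78 to 0 °C
Reagents that add atoms: tert-butyldimethylsilyl triflate, CC(C)(C)[Si](C)(C)OS(=O)(=O)C(F)(F)F
Why: Silylation with a silyl triflate and a hindered pyridine base covers both the primary and the hindered benzylic hydroxyl without enolizing the lactone, so no acidic O–H remains for the enolate step.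

Step 12
Reactants: 21 methyl 3-bromo-4-hydroxy-5-methoxybenzoate
Product: 22 methyl 3-bromo-4-{[tert-butyl(dimethyl)silyl]oxy}-5-methoxybenzoate
Conditions: t-BuMe2SiCl, imidazole, DMF, rt
Reagents that add atoms: tert-butyldimethylsilyl chloride, CC(C)(C)[Si](C)(C)Cl
Why: Standard silylation of the phenol; the aryl silyl ether tolerates acid and the aldol, and can later be removed by fluoride without touching the benzyl ether of ring D.

Step 13
Reactants: 22 methyl 3-bromo-4-{[tert-butyl(dimethyl)silyl]oxy}-5-methoxybenzoate, 10 (2-tert-butoxy-2-oxoethyl)zinc bromide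
Product: 23 methyl 3-(2-tert-butoxy-2-oxoethyl)-4-{[tert-butyl(dimethyl)silyl]oxy}-5-methoxybenzoate
Conditions: Pd2(dba)3 (cat.), XPhos, THF, 60 °C
Reagents that add atoms: (2-tert-butoxy-2-oxoethyl)zinc bromide (10), CC(C)(C)OC(=O)C[Zn]Br
Why: The same Negishi-type coupling of the zinc enolate as in step 6; the weakly basic organozinc tolerates the methyl ester and the aryl silyl ether.

Step 14
Reactants: 23 methyl 3-(2-tert-butoxy-2-oxoethyl)-4-{[tert-butyl(dimethyl)silyl]oxy}-5-methoxybenzoate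
Product: 24 2-[2-{[tert-butyl(dimethyl)silyl]oxy}-3-methoxy-5-(methoxycarbonyl)phenyl]acetic acid
Conditions: CF3CO2H, CH2Cl2, 0 °C to rt
Reagents that add atoms: none
Why: Acidolysis cleaves only the tert-butyl ester (loss of isobutene); the methyl benzoate and the electron-poor aryl silyl ether are stable to anhydrous acid.

Step 15
Reactants: 24 2-[2-{[tert-butyl(dimethyl)silyl]oxy}-3-methoxy-5-(methoxycarbonyl)phenyl]acetic acid, 13 (4S)-4-benzyl-1,3-oxazolidin-2-one
Product: 26 methyl 3-{2-[(4S)-4-benzyl-2-oxo-1,3-oxazolidin-3-yl]-2-oxoethyl}-4-{[tert-butyl(dimethyl)silyl]oxy}-5-methoxybenzoate, via mixed pivalic anhydride 25 (not isolated)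
Conditions: t-BuCOCl, Et3N, THF, −20 °C; then 13, LiCl, rt
Reagents that add atoms: (4S)-4-benzyl-1,3-oxazolidin-2-one (13), O=C1N[C@@H](Cc2ccccc2)CO1
Why: The same mixed-anhydride N-acylation as in step 8; its mild base leaves the aryl silyl ether and the methyl ester in place.

Step 16
Reactants: 26 methyl 3-{2-[(4S)-4-benzyl-2-oxo-1,3-oxazolidin-3-yl]-2-oxoethyl}-4-{[tert-butyl(dimethyl)silyl]oxy}-5-methoxybenzoate, 16 4-(benzyloxy)-3-methoxybenzaldehyde
Product: 27 methyl 3-[(2S,3S)-1-[(4S)-4-benzyl-2-oxo-1,3-oxazolidin-3-yl]-3-[4-(benzyloxy)-3-methoxyphenyl]-3-hydroxy-1-oxopropan-2-yl]-4-{[tert-butyl(dimethyl)silyl]oxy}-5-methoxybenzoate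
Conditions: Bu2BOTf, i-Pr2NEt, CH2Cl2, −78 to 0 °C; then 16, −78 to 0 °C; then pH 7 buffer, MeOH, H2O2, 0 °C
Reagents that add atoms: 4-(benzyloxy)-3-methoxybenzaldehyde (16), COc1cc(C=O)ccc1OCc1ccccc1
Why: In the Evans syn-aldol the dibutylboron Z-enolate reacts through a closed chair transition state with the auxiliary carbonyl turned away from the enolate oxygen, so the aldehyde adds opposite the 4-benzyl group; this sets the future C3′ (2S in the imide) with a syn carbinol.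

Step 17
Reactants: 27 methyl 3-[(2S,3S)-1-[(4S)-4-benzyl-2-oxo-1,3-oxazolidin-3-yl]-3-[4-(benzyloxy)-3-methoxyphenyl]-3-hydroxy-1-oxopropan-2-yl]-4-{[tert-butyl(dimethyl)silyl]oxy}-5-methoxybenzoate
Product: 28 methyl 3-[(1S,2R)-1-[4-(benzyloxy)-3-methoxyphenyl]-1,3-dihydroxypropan-2-yl]-4-{[tert-butyl(dimethyl)silyl]oxy}-5-methoxybenzoate
Conditions: NaBH4, THF/H2O, 0 °C to rt
Reagents that add atoms: none
Why: Reductive removal of the auxiliary as in step 10; the aromatic methyl ester is not reduced by NaBH4 under these conditions, and any early loss of the aryl silyl group would be harmless because step 18 removes it.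

Step 18
Reactants: 28 methyl 3-[(1S,2R)-1-[4-(benzyloxy)-3-methoxyphenyl]-1,3-dihydroxypropan-2-yl]-4-{[tert-butyl(dimethyl)silyl]oxy}-5-methoxybenzoate
Product: 30 methyl (2S,3R)-2-[4-(benzyloxy)-3-methoxyphenyl]-3-(hydroxymethyl)-7-methoxy-2,3-dihydro-1-benzofuran-5-carboxylate, via free phenol 29 (not isolated)
Conditions: Bu4NF, THF, 0 °C, AcOH quench; then TsOH·H2O (cat.), CH2Cl2, 0 °C to rt
Reagents that add atoms: none
Why: Fluoride frees the ring C phenol, and acid then ionizes the benzylic carbinol, stabilized by the para-benzyloxy group of ring D; the phenol traps the cation in a 5-exo closure (acid-catalyzed phenylcoumaran formation) that should give the more stable 2,3-trans ring, so C2′ follows from C3′.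

Step 19
Reactants: 30 methyl (2S,3R)-2-[4-(benzyloxy)-3-methoxyphenyl]-3-(hydroxymethyl)-7-methoxy-2,3-dihydro-1-benzofuran-5-carboxylate
Product: 31 methyl (2S,3R)-2-[4-(benzyloxy)-3-methoxyphenyl]-3-({[tert-butyl(dimethyl)silyl]oxy}methyl)-7-methoxy-2,3-dihydro-1-benzofuran-5-carboxylate
Conditions: t-BuMe2SiCl, imidazole, CH2Cl2, rt
Reagents that add atoms: tert-butyldimethylsilyl chloride, CC(C)(C)[Si](C)(C)Cl
Why: Silylation of the only free hydroxyl protects it through hydride reduction, bromination and the enolate alkylation; it is removed by fluoride together with the other silyl ethers in step 23.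

Step 20
Reactants: 31 methyl (2S,3R)-2-[4-(benzyloxy)-3-methoxyphenyl]-3-({[tert-butyl(dimethyl)silyl]oxy}methyl)-7-methoxy-2,3-dihydro-1-benzofuran-5-carboxylate
Product: 32 [(2S,3R)-2-[4-(benzyloxy)-3-methoxyphenyl]-3-({[tert-butyl(dimethyl)silyl]oxy}methyl)-7-methoxy-2,3-dihydro-1-benzofuran-5-yl]methanol
Conditions: i-Bu2AlH, CH2Cl2, −78 to 0 °C
Reagents that add atoms: none
Why: Hydride reduction of the aromatic methyl ester to the benzylic alcohol; the silyl ether, the benzyl ether and the cyclic benzylic ether are inert to i-Bu2AlH.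

Step 21
Reactants: 32 [(2S,3R)-2-[4-(benzyloxy)-3-methoxyphenyl]-3-({[tert-butyl(dimethyl)silyl]oxy}methyl)-7-methoxy-2,3-dihydro-1-benzofuran-5-yl]methanol
Product: 33 {[(2S,3R)-2-[4-(benzyloxy)-3-methoxyphenyl]-5-(bromomethyl)-7-methoxy-2,3-dihydro-1-benzofuran-3-yl]methoxy}(tert-butyl)dimethylsilane
Conditions: CBr4, PPh3, CH2Cl2, 0 °C
Reagents that add atoms: tetrabromomethane, BrC(Br)(Br)Br
Why: The Appel reaction converts the primary benzylic alcohol to the bromide under neutral conditions that spare the silyl ether and the acid-sensitive 2-aryl-dihydrobenzofuran; the electron-rich bromide is to be used at once.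

Step 22
Reactants: 20 (4R)-4-({4-(benzyloxy)-3-[(1S,2S)-1-[4-(benzyloxy)-3-methoxyphenyl]-1,3-bis{[tert-butyl(dimethyl)silyl]oxy}propan-2-yl]-5-methoxyphenyl}methyl)oxolan-2-one, 33 {[(2S,3R)-2-[4-(benzyloxy)-3-methoxyphenyl]-5-(bromomethyl)-7-methoxy-2,3-dihydro-1-benzofuran-3-yl]methoxy}(tert-butyl)dimethylsilane
Product: 34 (3R,4R)-4-({4-(benzyloxy)-3-[(1S,2S)-1-[4-(benzyloxy)-3-methoxyphenyl]-1,3-bis{[tert-butyl(dimethyl)silyl]oxy}propan-2-yl]-5-methoxyphenyl}methyl)-3-{[(2S,3R)-2-[4-(benzyloxy)-3-methoxyphenyl]-3-({[tert-butyl(dimethyl)silyl]oxy}methyl)-7-methoxy-2,3-dihydro-1-benzofuran-5-yl]methyl}oxolan-2-one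
Conditions: LiN(SiMe3)2, THF, −78 °C; then 33, DMPU, −78 to −30 °C
Reagents that add atoms: none
Why: Alkylation of the lithium enolate of a 4-substituted γ-butyrolactone with a benzylic bromide takes place anti to the C4 substituent (1,2-induction), which should give the 3,4-trans lactone and fix C3 as R.

Step 23
Reactants: 34 (3R,4R)-4-({4-(benzyloxy)-3-[(1S,2S)-1-[4-(benzyloxy)-3-methoxyphenyl]-1,3-bis{[tert-butyl(dimethyl)silyl]oxy}propan-2-yl]-5-methoxyphenyl}methyl)-3-{[(2S,3R)-2-[4-(benzyloxy)-3-methoxyphenyl]-3-({[tert-butyl(dimethyl)silyl]oxy}methyl)-7-methoxy-2,3-dihydro-1-benzofuran-5-yl]methyl}oxolan-2-one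
Product: 35 (3R,4R)-4-({4-(benzyloxy)-3-[(1S,2S)-1-[4-(benzyloxy)-3-methoxyphenyl]-1,3-dihydroxypropan-2-yl]-5-methoxyphenyl}methyl)-3-{[(2S,3R)-2-[4-(benzyloxy)-3-methoxyphenyl]-3-(hydroxymethyl)-7-methoxy-2,3-dihydro-1-benzofuran-5-yl]methyl}oxolan-2-one
Conditions: Bu4NF, AcOH, THF, rt
Reagents that add atoms: none
Why: Buffered fluoride cleaves the three silyl ethers without acid, so neither the benzylic carbinol C7 nor the benzylic ether C2′ can ionize; any lactone opening or C3 epimerization would return to the more stable trans lactone.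

Step 24
Reactants: 35 (3R,4R)-4-({4-(benzyloxy)-3-[(1S,2S)-1-[4-(benzyloxy)-3-methoxyphenyl]-1,3-dihydroxypropan-2-yl]-5-methoxyphenyl}methyl)-3-{[(2S,3R)-2-[4-(benzyloxy)-3-methoxyphenyl]-3-(hydroxymethyl)-7-methoxy-2,3-dihydro-1-benzofuran-5-yl]methyl}oxolan-2-one
Product: 36 (3R,4R)-4-({3-[(1S,2S)-1,3-dihydroxy-1-(4-hydroxy-3-methoxyphenyl)propan-2-yl]-4-hydroxy-5-methoxyphenyl}methyl)-3-{[(2S,3R)-2-(4-hydroxy-3-methoxyphenyl)-3-(hydroxymethyl)-7-methoxy-2,3-dihydro-1-benzofuran-5-yl]methyl}oxolan-2-one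
Conditions: H2 (1 atm), Pd/C, EtOAc/EtOH, rt
Reagents that add atoms: none
Why: Hydrogenolysis of the three aryl benzyl ethers over palladium on carbon under neutral conditions should be much faster than cleavage of the benzylic alcohol or of the dihydrobenzofuran C–O bond, and releases the target.

**Compound list**

1 | eugenol (4-allyl-2-methoxyphenol) | C=CCc1ccc(O)c(OC)c1 | starting material
2 | 4-allyl-2-bromo-6-methoxyphenol | C=CCc1cc(Br)c(O)c(OC)c1 | intermediate
3 | benzyl bromide | BrCc1ccccc1 | starting material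
4 | 5-allyl-2-(benzyloxy)-1-bromo-3-methoxybenzene | C=CCc1cc(Br)c(OCc2ccccc2)c(OC)c1 | intermediate
5 | trichloroacetyl chloride | ClC(=O)C(Cl)(Cl)Cl | starting material
6 | dichloroketene | ClC(Cl)=C=O | intermediate (not isolated)
7 | rac-3-{[4-(benzyloxy)-3-bromo-5-methoxyphenyl]methyl}-2,2-dichlorocyclobutan-1-one | O=C1CC(Cc2cc(Br)c(OCc3ccccc3)c(OC)c2)C1(Cl)Cl | intermediate
8 | 3-{[4-(benzyloxy)-3-bromo-5-methoxyphenyl]methyl}cyclobutan-1-one | O=C1CC(Cc2cc(Br)c(OCc3ccccc3)c(OC)c2)C1 | intermediate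
9 | (4R)-4-{[4-(benzyloxy)-3-bromo-5-methoxyphenyl]methyl}oxolan-2-one | O=C1C[C@@H](Cc2cc(Br)c(OCc3ccccc3)c(OC)c2)CO1 | intermediate
10 | (2-tert-butoxy-2-oxoethyl)zinc bromide | CC(C)(C)OC(=O)C[Zn]Br | starting material
11 | tert-butyl 2-[2-(benzyloxy)-3-methoxy-5-{[(3R)-5-oxooxolan-3-yl]methyl}phenyl]acetate | O=C1C[C@@H](Cc2cc(CC(=O)OC(C)(C)C)c(OCc3ccccc3)c(OC)c2)CO1 | intermediate
12 | 2-[2-(benzyloxy)-3-methoxy-5-{[(3R)-5-oxooxolan-3-yl]methyl}phenyl]acetic acid | O=C1C[C@@H](Cc2cc(CC(=O)O)c(OCc3ccccc3)c(OC)c2)CO1 | intermediate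
13 | (4S)-4-benzyl-1,3-oxazolidin-2-one | O=C1N[C@@H](Cc2ccccc2)CO1 | starting material
14 | mixed pivalic anhydride of acid 12 | O=C1C[C@@H](Cc2cc(CC(=O)OC(=O)C(C)(C)C)c(OCc3ccccc3)c(OC)c2)CO1 | intermediate (not isolated)
15 | (4S)-4-benzyl-3-{2-[2-(benzyloxy)-3-methoxy-5-{[(3R)-5-oxooxolan-3-yl]methyl}phenyl]acetyl}-1,3-oxazolidin-2-one | O=C1C[C@@H](Cc2cc(CC(=O)N3[C@@H](Cc4ccccc4)COC3=O)c(OCc3ccccc3)c(OC)c2)CO1 | intermediate
16 | 4-(benzyloxy)-3-methoxybenzaldehyde | COc1cc(C=O)ccc1OCc1ccccc1 | starting material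
17 | O-trimethylsilyl ether of aldol adduct 18 | COc1cc([C@@H](O[Si](C)(C)C)[C@H](C(=O)N2[C@@H](Cc3ccccc3)COC2=O)c2cc(C[C@H]3COC(=O)C3)cc(OC)c2OCc2ccccc2)ccc1OCc1ccccc1 | intermediate (not isolated)
18 | (4S)-4-benzyl-3-[(2R,3S)-2-[2-(benzyloxy)-3-methoxy-5-{[(3R)-5-oxooxolan-3-yl]methyl}phenyl]-3-[4-(benzyloxy)-3-methoxyphenyl]-3-hydroxypropanoyl]-1,3-oxazolidin-2-one | COc1cc([C@@H](O)[C@H](C(=O)N2[C@@H](Cc3ccccc3)COC2=O)c2cc(C[C@H]3COC(=O)C3)cc(OC)c2OCc2ccccc2)ccc1OCc1ccccc1 | intermediate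
19 | (4R)-4-({4-(benzyloxy)-3-[(1S,2S)-1-[4-(benzyloxy)-3-methoxyphenyl]-1,3-dihydroxypropan-2-yl]-5-methoxyphenyl}methyl)oxolan-2-one | COc1cc([C@@H](O)[C@H](CO)c2cc(C[C@H]3COC(=O)C3)cc(OC)c2OCc2ccccc2)ccc1OCc1ccccc1 | intermediate
20 | (4R)-4-({4-(benzyloxy)-3-[(1S,2S)-1-[4-(benzyloxy)-3-methoxyphenyl]-1,3-bis{[tert-butyl(dimethyl)silyl]oxy}propan-2-yl]-5-methoxyphenyl}methyl)oxolan-2-one | COc1cc([C@@H](O[Si](C)(C)C(C)(C)C)[C@H](CO[Si](C)(C)C(C)(C)C)c2cc(C[C@H]3COC(=O)C3)cc(OC)c2OCc2ccccc2)ccc1OCc1ccccc1 | intermediate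
21 | methyl 3-bromo-4-hydroxy-5-methoxybenzoate | COC(=O)c1cc(Br)c(O)c(OC)c1 | starting material
22 | methyl 3-bromo-4-{[tert-butyl(dimethyl)silyl]oxy}-5-methoxybenzoate | COC(=O)c1cc(Br)c(O[Si](C)(C)C(C)(C)C)c(OC)c1 | intermediate
23 | methyl 3-(2-tert-butoxy-2-oxoethyl)-4-{[tert-butyl(dimethyl)silyl]oxy}-5-methoxybenzoate | COC(=O)c1cc(CC(=O)OC(C)(C)C)c(O[Si](C)(C)C(C)(C)C)c(OC)c1 | intermediate
24 | 2-[2-{[tert-butyl(dimethyl)silyl]oxy}-3-methoxy-5-(methoxycarbonyl)phenyl]acetic acid | COC(=O)c1cc(CC(=O)O)c(O[Si](C)(C)C(C)(C)C)c(OC)c1 | intermediate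
25 | mixed pivalic anhydride of acid 24 | COC(=O)c1cc(CC(=O)OC(=O)C(C)(C)C)c(O[Si](C)(C)C(C)(C)C)c(OC)c1 | intermediate (not isolated)
26 | methyl 3-{2-[(4S)-4-benzyl-2-oxo-1,3-oxazolidin-3-yl]-2-oxoethyl}-4-{[tert-butyl(dimethyl)silyl]oxy}-5-methoxybenzoate | COC(=O)c1cc(CC(=O)N2[C@@H](Cc3ccccc3)COC2=O)c(O[Si](C)(C)C(C)(C)C)c(OC)c1 | intermediate
27 | methyl 3-[(2S,3S)-1-[(4S)-4-benzyl-2-oxo-1,3-oxazolidin-3-yl]-3-[4-(benzyloxy)-3-methoxyphenyl]-3-hydroxy-1-oxopropan-2-yl]-4-{[tert-butyl(dimethyl)silyl]oxy}-5-methoxybenzoate | COC(=O)c1cc(OC)c(O[Si](C)(C)C(C)(C)C)c(c1)[C@@H]([C@H](O)c1ccc(OCc2ccccc2)c(OC)c1)C(=O)N1[C@@H](Cc2ccccc2)COC1=O | intermediate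
28 | methyl 3-[(1S,2R)-1-[4-(benzyloxy)-3-methoxyphenyl]-1,3-dihydroxypropan-2-yl]-4-{[tert-butyl(dimethyl)silyl]oxy}-5-methoxybenzoate | COC(=O)c1cc(OC)c(O[Si](C)(C)C(C)(C)C)c(c1)[C@@H]([C@H](O)c1ccc(OCc2ccccc2)c(OC)c1)CO | intermediate
29 | methyl 3-[(1S,2R)-1-[4-(benzyloxy)-3-methoxyphenyl]-1,3-dihydroxypropan-2-yl]-4-hydroxy-5-methoxybenzoate | COC(=O)c1cc(OC)c(O)c(c1)[C@@H]([C@H](O)c1ccc(OCc2ccccc2)c(OC)c1)CO | intermediate (not isolated)
30 | methyl (2S,3R)-2-[4-(benzyloxy)-3-methoxyphenyl]-3-(hydroxymethyl)-7-methoxy-2,3-dihydro-1-benzofuran-5-carboxylate | COC(=O)c1cc(OC)c2c(c1)[C@H](CO)[C@@H](c1ccc(OCc3ccccc3)c(OC)c1)O2 | intermediate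
31 | methyl (2S,3R)-2-[4-(benzyloxy)-3-methoxyphenyl]-3-({[tert-butyl(dimethyl)silyl]oxy}methyl)-7-methoxy-2,3-dihydro-1-benzofuran-5-carboxylate | COC(=O)c1cc(OC)c2c(c1)[C@H](CO[Si](C)(C)C(C)(C)C)[C@@H](c1ccc(OCc3ccccc3)c(OC)c1)O2 | intermediate
32 | [(2S,3R)-2-[4-(benzyloxy)-3-methoxyphenyl]-3-({[tert-butyl(dimethyl)silyl]oxy}methyl)-7-methoxy-2,3-dihydro-1-benzofuran-5-yl]methanol | OCc1cc(OC)c2c(c1)[C@H](CO[Si](C)(C)C(C)(C)C)[C@@H](c1ccc(OCc3ccccc3)c(OC)c1)O2 | intermediate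
33 | {[(2S,3R)-2-[4-(benzyloxy)-3-methoxyphenyl]-5-(bromomethyl)-7-methoxy-2,3-dihydro-1-benzofuran-3-yl]methoxy}(tert-butyl)dimethylsilane | BrCc1cc(OC)c2c(c1)[C@H](CO[Si](C)(C)C(C)(C)C)[C@@H](c1ccc(OCc3ccccc3)c(OC)c1)O2 | intermediate
34 | (3R,4R)-4-({4-(benzyloxy)-3-[(1S,2S)-1-[4-(benzyloxy)-3-methoxyphenyl]-1,3-bis{[tert-butyl(dimethyl)silyl]oxy}propan-2-yl]-5-methoxyphenyl}methyl)-3-{[(2S,3R)-2-[4-(benzyloxy)-3-methoxyphenyl]-3-({[tert-butyl(dimethyl)silyl]oxy}methyl)-7-methoxy-2,3-dihydro-1-benzofuran-5-yl]methyl}oxolan-2-one | COc1cc([C@@H](O[Si](C)(C)C(C)(C)C)[C@H](CO[Si](C)(C)C(C)(C)C)c2cc(C[C@H]3COC(=O)[C@@H]3Cc3cc(OC)c4c(c3)[C@H](CO[Si](C)(C)C(C)(C)C)[C@@H](c3ccc(OCc5ccccc5)c(OC)c3)O4)cc(OC)c2OCc2ccccc2)ccc1OCc1ccccc1 | intermediate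
35 | (3R,4R)-4-({4-(benzyloxy)-3-[(1S,2S)-1-[4-(benzyloxy)-3-methoxyphenyl]-1,3-dihydroxypropan-2-yl]-5-methoxyphenyl}methyl)-3-{[(2S,3R)-2-[4-(benzyloxy)-3-methoxyphenyl]-3-(hydroxymethyl)-7-methoxy-2,3-dihydro-1-benzofuran-5-yl]methyl}oxolan-2-one | COc1cc([C@@H](O)[C@H](CO)c2cc(C[C@H]3COC(=O)[C@@H]3Cc3cc(OC)c4c(c3)[C@H](CO)[C@@H](c3ccc(OCc5ccccc5)c(OC)c3)O4)cc(OC)c2OCc2ccccc2)ccc1OCc1ccccc1 | intermediate
36 | (3R,4R)-4-({3-[(1S,2S)-1,3-dihydroxy-1-(4-hydroxy-3-methoxyphenyl)propan-2-yl]-4-hydroxy-5-methoxyphenyl}methyl)-3-{[(2S,3R)-2-(4-hydroxy-3-methoxyphenyl)-3-(hydroxymethyl)-7-methoxy-2,3-dihydro-1-benzofuran-5-yl]methyl}oxolan-2-one | COc1cc([C@@H](O)[C@H](CO)c2cc(C[C@H]3COC(=O)[C@@H]3Cc3cc(OC)c4c(c3)[C@H](CO)[C@@H](c3ccc(O)c(OC)c3)O4)cc(OC)c2O)ccc1O | target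

**Step count and risks**

Total steps: 24. Longest linear sequence: 14 steps (steps 1–11 from eugenol, then steps 22–24); the dihydrobenzofuran branch (steps 12–21) joins at step 22.

The three steps most likely to fail:

Step 5. The two enantiotopic CH2 groups may be told apart only partly, because the arylmethyl group sits one carbon away from the ring and far from the metal-bound carbonyl. The shortfall in enantiomeric purity would reappear as diastereomers after step 9. The fallback sets out from 8 and comes back at 9. Cyclobutanone 8 would be oxidized without a chiral catalyst (m-CPBA, NaHCO3, CH2Cl2), the same ring expansion, to rac-4-{[4-(benzyloxy)-3-bromo-5-methoxyphenyl]methyl}oxolan-2-one F1. The lactone would be opened by heating with (S)-1-phenylethylamine (2-hydroxypyridine, toluene, 80 °C) to the two diastereomeric hydroxy amides, (3R)-3-{[4-(benzyloxy)-3-bromo-5-methoxyphenyl]methyl}-4-hydroxy-N-[(1S)-1-phenylethyl]butanamide F2 and (3S)-3-{[4-(benzyloxy)-3-bromo-5-methoxyphenyl]methyl}-4-hydroxy-N-[(1S)-1-phenylethyl]butanamide F3. These would be separated by crystallization or chromatography, and F2 would be relactonized with TsOH·H2O in hot toluene to 9 (classical resolution through diastereomeric amides).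

Step 9. The stabilized arylacetyl enolate may be silylated instead of adding to the electron-rich aldehyde, or the aldol may equilibrate before silyl trapping, which would lower conversion or anti selectivity. The fallback sets out from 12 and comes back at 20; it uses the boron syn-aldol and then inverts C7.
- Acid 12 would be coupled through mixed anhydride 14 with (R)-4-benzyl-1,3-oxazolidin-2-one to (4R)-4-benzyl-3-{2-[2-(benzyloxy)-3-methoxy-5-{[(3R)-5-oxooxolan-3-yl]methyl}phenyl]acetyl}-1,3-oxazolidin-2-one F4.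
- Bu2BOTf/i-Pr2NEt aldol with 16 would give the syn adduct (4R)-4-benzyl-3-[(2R,3R)-2-[2-(benzyloxy)-3-methoxy-5-{[(3R)-5-oxooxolan-3-yl]methyl}phenyl]-3-[4-(benzyloxy)-3-methoxyphenyl]-3-hydroxypropanoyl]-1,3-oxazolidin-2-one F5.
- NaBH4 in wet THF would give the syn diol (4R)-4-({4-(benzyloxy)-3-[(1R,2S)-1-[4-(benzyloxy)-3-methoxyphenyl]-1,3-dihydroxypropan-2-yl]-5-methoxyphenyl}methyl)oxolan-2-one F6.
- Selective silylation of the primary hydroxyl (t-BuMe2SiCl, imidazole) would give (4R)-4-({4-(benzyloxy)-3-[(1R,2S)-1-[4-(benzyloxy)-3-methoxyphenyl]-3-{[tert-butyl(dimethyl)silyl]oxy}-1-hydroxypropan-2-yl]-5-methoxyphenyl}methyl)oxolan-2-one F7.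
- Mitsunobu inversion at C7 (4-nitrobenzoic acid, PPh3, DIAD) would give (1S,2S)-1-[4-(benzyloxy)-3-methoxyphenyl]-2-[2-(benzyloxy)-3-methoxy-5-{[(3R)-5-oxooxolan-3-yl]methyl}phenyl]-3-{[tert-butyl(dimethyl)silyl]oxy}propyl 4-nitrobenzoate F8.
- Methanolysis (K2CO3, MeOH, 0 °C) would give (4R)-4-({4-(benzyloxy)-3-[(1S,2S)-1-[4-(benzyloxy)-3-methoxyphenyl]-3-{[tert-butyl(dimethyl)silyl]oxy}-1-hydroxypropan-2-yl]-5-methoxyphenyl}methyl)oxolan-2-one F9.
- Silylation of the remaining hydroxyl (t-BuMe2SiOTf, 2,6-lutidine) would give 20.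

Step 18. With the ring D phenol still benzylated, the benzylic cation may lose a proton to a stilbene, or the closure may not be fully trans-selective. The fallback sets out from 28 and comes back at 30; it uses the milder para-quinone methide pathway. After fluoride desilylation to 29, hydrogenolysis (H2, Pd/C, EtOAc) would remove the ring D benzyl group to give methyl 3-[(1S,2R)-1,3-dihydroxy-1-(4-hydroxy-3-methoxyphenyl)propan-2-yl]-4-hydroxy-5-methoxybenzoate F10. Dilute acid (HCl, dioxane/H2O, rt) would then form the quinone methide, which the ring C phenol closes to the trans phenylcoumaran methyl (2S,3R)-2-(4-hydroxy-3-methoxyphenyl)-3-(hydroxymethyl)-7-methoxy-2,3-dihydro-1-benzofuran-5-carboxylate F11. Selective O-benzylation of the phenol (BnBr, K2CO3, acetone) would return 30.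

**Further compounds**

F1 | step 5 | rac-4-{[4-(benzyloxy)-3-bromo-5-methoxyphenyl]methyl}oxolan-2-one | O=C1CC(Cc2cc(Br)c(OCc3ccccc3)c(OC)c2)CO1
F2 | step 5 | (3R)-3-{[4-(benzyloxy)-3-bromo-5-methoxyphenyl]methyl}-4-hydroxy-N-[(1S)-1-phenylethyl]butanamide | O=C(C[C@@H](Cc1cc(Br)c(OCc2ccccc2)c(OC)c1)CO)N[C@@H](C)c1ccccc1
F3 | step 5 | (3S)-3-{[4-(benzyloxy)-3-bromo-5-methoxyphenyl]methyl}-4-hydroxy-N-[(1S)-1-phenylethyl]butanamide | O=C(C[C@H](Cc1cc(Br)c(OCc2ccccc2)c(OC)c1)CO)N[C@@H](C)c1ccccc1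
F4 | step 9 | (4R)-4-benzyl-3-{2-[2-(benzyloxy)-3-methoxy-5-{[(3R)-5-oxooxolan-3-yl]methyl}phenyl]acetyl}-1,3-oxazolidin-2-one | O=C1C[C@@H](Cc2cc(CC(=O)N3[C@H](Cc4ccccc4)COC3=O)c(OCc3ccccc3)c(OC)c2)CO1
F5 | step 9 | (4R)-4-benzyl-3-[(2R,3R)-2-[2-(benzyloxy)-3-methoxy-5-{[(3R)-5-oxooxolan-3-yl]methyl}phenyl]-3-[4-(benzyloxy)-3-methoxyphenyl]-3-hydroxypropanoyl]-1,3-oxazolidin-2-one | COc1cc([C@H](O)[C@H](C(=O)N2[C@H](Cc3ccccc3)COC2=O)c2cc(C[C@H]3COC(=O)C3)cc(OC)c2OCc2ccccc2)ccc1OCc1ccccc1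
F6 | step 9 | (4R)-4-({4-(benzyloxy)-3-[(1R,2S)-1-[4-(benzyloxy)-3-methoxyphenyl]-1,3-dihydroxypropan-2-yl]-5-methoxyphenyl}methyl)oxolan-2-one | COc1cc([C@H](O)[C@H](CO)c2cc(C[C@H]3COC(=O)C3)cc(OC)c2OCc2ccccc2)ccc1OCc1ccccc1
F7 | step 9 | (4R)-4-({4-(benzyloxy)-3-[(1R,2S)-1-[4-(benzyloxy)-3-methoxyphenyl]-3-{[tert-butyl(dimethyl)silyl]oxy}-1-hydroxypropan-2-yl]-5-methoxyphenyl}methyl)oxolan-2-one | COc1cc([C@H](O)[C@H](CO[Si](C)(C)C(C)(C)C)c2cc(C[C@H]3COC(=O)C3)cc(OC)c2OCc2ccccc2)ccc1OCc1ccccc1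
F8 | step 9 | (1S,2S)-1-[4-(benzyloxy)-3-methoxyphenyl]-2-[2-(benzyloxy)-3-methoxy-5-{[(3R)-5-oxooxolan-3-yl]methyl}phenyl]-3-{[tert-butyl(dimethyl)silyl]oxy}propyl 4-nitrobenzoate | COc1cc([C@@H](OC(=O)c2ccc(cc2)[N+](=O)[O-])[C@H](CO[Si](C)(C)C(C)(C)C)c2cc(C[C@H]3COC(=O)C3)cc(OC)c2OCc2ccccc2)ccc1OCc1ccccc1
F9 | step 9 | (4R)-4-({4-(benzyloxy)-3-[(1S,2S)-1-[4-(benzyloxy)-3-methoxyphenyl]-3-{[tert-butyl(dimethyl)silyl]oxy}-1-hydroxypropan-2-yl]-5-methoxyphenyl}methyl)oxolan-2-one | COc1cc([C@@H](O)[C@H](CO[Si](C)(C)C(C)(C)C)c2cc(C[C@H]3COC(=O)C3)cc(OC)c2OCc2ccccc2)ccc1OCc1ccccc1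
F10 | step 18 | methyl 3-[(1S,2R)-1,3-dihydroxy-1-(4-hydroxy-3-methoxyphenyl)propan-2-yl]-4-hydroxy-5-methoxybenzoate | COC(=O)c1cc(OC)c(O)c(c1)[C@@H]([C@H](O)c1ccc(O)c(OC)c1)CO
F11 | step 18 | methyl (2S,3R)-2-(4-hydroxy-3-methoxyphenyl)-3-(hydroxymethyl)-7-methoxy-2,3-dihydro-1-benzofuran-5-carboxylate | COC(=O)c1cc(OC)c2c(c1)[C@H](CO)[C@@H](c1ccc(O)c(OC)c1)O2
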